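**Strategy.** The chain C2–C3–C3''–C2'', which carries all four stereocentres and links the two pyranone rings C, is treated as four adjacent carbons of a cyclohexene whose two alkene carbons are sacrificial. One Diels–Alder reaction between an E,E-1,4-bis(4-methoxyphenyl)butadiene and an E-1,4-bis(2-fluoro-4-methoxyphenyl)butenedione forms the C2–C3 and C2''–C3'' bonds and locks C2 and C2'' in the unlike (meso) relation as a cis-3,6-diaryl cyclohexene. Ozonolysis and Baeyer–Villiger oxidation then put oxygen on C2 and C2'' with retention. These oxygens close both rings C by displacing the ortho fluorides of rings A, base corrects C3'', and demethylation gives the target.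

Key step: step 3

Assumption: the target SMILES encodes the meso isomer (2S,3R,2''R,3''S) with both rings C 2,3-trans, so racemic intermediates suffice and both enantiomers of each converge on one achiral product.

**Route**

Step 1
Reactants: 1 (E)-4-methoxycinnamaldehyde; 2 diethyl (4-methoxybenzyl)phosphonate
Product: 3 (1E,3E)-1,4-bis(4-methoxyphenyl)buta-1,3-diene
Conditions: KOtBu, THF, 0 °C → rt
Reagents that add atoms: none
Why: Horner–Wadsworth–Emmons olefination: the potassium phosphonate carbanion adds reversibly to the enal and syn-eliminates diethyl phosphate through the less crowded oxaphosphetane, so the new aryl-substituted alkene should form E while the existing E alkene is untouched, and the symmetric E,E diene should crystallise readily.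

Step 2
Reactants: 4 fumaryl chloride; 5 3-fluoroanisole (2 equiv)
Product: 6 (2E)-1,4-bis(2-fluoro-4-methoxyphenyl)but-2-ene-1,4-dione
Conditions: AlCl3, CH2Cl2, 0 °C → rt; then ice/aq. HCl
Reagents that add atoms: none
Why: Twofold Friedel–Crafts acylation: each acylium end of fumaryl chloride should attack 3-fluoroanisole para to the methoxy group (the position ortho to fluorine), which is the most activated and least hindered site, with the E alkene geometry carried over unchanged, and the symmetric para,para product should be separable from minor regioisomers by crystallisation.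

Step 3
Reactants: 3 (1E,3E)-1,4-bis(4-methoxyphenyl)buta-1,3-diene; 6 (2E)-1,4-bis(2-fluoro-4-methoxyphenyl)but-2-ene-1,4-dione
Product: 7 rac-(3S,4S,5S,6R)-4,5-bis(2-fluoro-4-methoxybenzoyl)-3,6-bis(4-methoxyphenyl)cyclohex-1-ene (aryl groups at C3/C6 cis, aroyl groups at C4/C5 trans)
Conditions: o-xylene, 150 °C, sealed tube, BHT (cat.), dark
Reagents that add atoms: none
Why: The reaction is a concerted thermal [4+2] cycloaddition of normal electron demand (electron-rich bis-anisyl diene, electron-poor enedione), and the closest known reaction type is the Diels–Alder addition of E,E-1,4-diarylbutadienes to trans-1,2-diaroylethylenes. The cyclohexene ring is closed intermolecularly by suprafacial–suprafacial formation of the two sigma bonds that later become C2–C3 and C2''–C3''. The two aryl-bearing stereocentres are fixed cis by the E,E geometry of the diene reacting through its s-cis conformer, and the two aroyl-bearing stereocentres are fixed trans by the retained E geometry of the dienophile. Both partners are symmetric, so there is no regiochemical question, and because the dienophile is C2-symmetric the endo and exo approaches give the same racemic diastereomer (one aroyl cis, one trans to its neighbouring aryl). The only selectivity needed is therefore the cis relation of the aryl-bearing carbons, which the diene geometry secures, and both enantiomers of 7 later converge on the meso product. The methoxy and fluoro groups are spectators, while BHT and exclusion of light suppress radical oligomerisation of 3 and E/Z isomerisation of 6.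

Step 4
Reactants: 7 rac-cis-3,6-diaryl-trans-4,5-diaroylcyclohexene
Product: 8 rac-3,4-bis(2-fluoro-4-methoxybenzoyl)-2,5-bis(4-methoxyphenyl)hexanedial (four stereocentres as in 7)
Conditions: O3, CH2Cl2, −78 °C (Sudan Red 7B end point); PPh3, −78 °C → rt
Reagents that add atoms: ozone, [O-][O+]=O
Why: Ozonolysis (1,3-dipolar cycloaddition of ozone, cycloreversion and recombination to the ozonide, then reduction by PPh3) cleaves the only C=C bond, which reacts far faster than the anisole rings when ozone is dosed to the indicator end point at −78 °C, and no stereocentre is involved, the crude dialdehyde being taken on at once to limit enolisation at its two benzylic formyl-bearing carbons.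

Step 5
Reactants: 8 rac-dialdehyde
Product: 9 rac-2,3-bis(2-fluoro-4-methoxybenzoyl)-1,4-bis(4-methoxyphenyl)butane-1,4-diyl diformate (four stereocentres as in 7)
Conditions: mCPBA, NaHCO3, CH2Cl2, 0 °C → rt
Reagents that add atoms: mCPBA (3-chloroperoxybenzoic acid), O=C(OO)c1cccc(Cl)c1
Why: Baeyer–Villiger oxidation: in the Criegee adduct of each α-aryl, α-branched aldehyde the secondary benzylic carbon should migrate to oxygen in preference to hydride and does so with retention of configuration, which places oxygen on the future C2 and C2'' without touching their cis relation, while the electron-poorer, hindered ortho-fluoroaryl ketones react much more slowly with the buffered peracid.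

Step 6
Reactants: 9 rac-diformate
Product: 12 meso-(2S,3R,2''R,3''S)-7,7''-dimethoxy-2,2''-bis(4-methoxyphenyl)-3,3''-bichroman-4,4''-dione, via bis(β-hydroxy ketone) 10 (not isolated), via trans-cis biflavanone 11 (not isolated)
Conditions: K2CO3, MeOH/DMF (1:4), 0 °C → 45 °C
Reagents that add atoms: none
Why: Base-mediated transesterification removes both formyl groups as methyl formate, each liberated alkoxide then closes a ring C by intramolecular nucleophilic aromatic substitution (addition–elimination) at the ketone-activated C–F carbon of ring A with the C2–O and C2''–O bonds intact (hence retention), and carbonate finally epimerises the single 2,3-cis ring at C3'' through its enolate to the pseudo-diequatorial 2,3-trans arrangement, which with the fixed unlike C2/C2'' pair can only be the meso isomer.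

Step 7
Reactants: 12 meso-tetramethyl ether
Product: 13 meso-(2S,3R,2''R,3''S)-7,7''-dihydroxy-2,2''-bis(4-hydroxyphenyl)-3,3''-bichroman-4,4''-dione (CNP0231820.1)
Conditions: BBr3, CH2Cl2, −78 °C → 0 °C; then MeOH, H2O
Reagents that add atoms: none
Why: Lewis-acid cleavage of the four aryl methyl ethers (BBr3 coordination to each ether oxygen followed by bromide attack on methyl) is standard for methoxyflavanones and, kept at or below 0 °C to disfavour ionisation of the benzylic C2–O1 bonds, should leave C2/C2'' untouched, while C3/C3'' already sit in their thermodynamically preferred trans arrangement.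

**Compound list** (racemic compounds are drawn as one enantiomer)

1 | (E)-4-methoxycinnamaldehyde | COc1ccc(/C=C/C=O)cc1 | starting material
2 | diethyl (4-methoxybenzyl)phosphonate | CCOP(=O)(Cc1ccc(OC)cc1)OCC | starting material
3 | (1E,3E)-1,4-bis(4-methoxyphenyl)buta-1,3-diene | COc1ccc(/C=C/C=C/c2ccc(OC)cc2)cc1 | intermediate
4 | fumaryl chloride | O=C(Cl)/C=C/C(=O)Cl | starting material
5 | 3-fluoroanisole | COc1cccc(F)c1 | starting material
6 | (2E)-1,4-bis(2-fluoro-4-methoxyphenyl)but-2-ene-1,4-dione | O=C(/C=C/C(=O)c1ccc(OC)cc1F)c1ccc(OC)cc1F | intermediate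
7 | rac-(3S,4S,5S,6R)-4,5-bis(2-fluoro-4-methoxybenzoyl)-3,6-bis(4-methoxyphenyl)cyclohex-1-ene (3,6-cis, 4,5-trans) | C1=C[C@H](c2ccc(OC)cc2)[C@H](C(=O)c2ccc(OC)cc2F)[C@@H](C(=O)c2ccc(OC)cc2F)[C@@H]1c1ccc(OC)cc1 | intermediate
8 | rac-3,4-bis(2-fluoro-4-methoxybenzoyl)-2,5-bis(4-methoxyphenyl)hexanedial (configuration of 7 retained) | O=C[C@H](c1ccc(OC)cc1)[C@H](C(=O)c1ccc(OC)cc1F)[C@@H](C(=O)c1ccc(OC)cc1F)[C@@H](C=O)c1ccc(OC)cc1 | intermediate
9 | rac-2,3-bis(2-fluoro-4-methoxybenzoyl)-1,4-bis(4-methoxyphenyl)butane-1,4-diyl diformate (configuration of 7 retained) | O=CO[C@H](c1ccc(OC)cc1)[C@H](C(=O)c1ccc(OC)cc1F)[C@@H](C(=O)c1ccc(OC)cc1F)[C@@H](OC=O)c1ccc(OC)cc1 | intermediate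
10 | rac-1,4-bis(2-fluoro-4-methoxyphenyl)-2,3-bis[hydroxy(4-methoxyphenyl)methyl]butane-1,4-dione (bis(β-hydroxy ketone), formed in the flask) | O[C@H](c1ccc(OC)cc1)[C@H](C(=O)c1ccc(OC)cc1F)[C@@H](C(=O)c1ccc(OC)cc1F)[C@@H](O)c1ccc(OC)cc1 | intermediate
11 | rac-(2S,3R,2''R,3''R)-7,7''-dimethoxy-2,2''-bis(4-methoxyphenyl)-3,3''-bichroman-4,4''-dione (one ring 2,3-trans, the other 2,3-cis; formed in the flask) | O=C1c2ccc(OC)cc2O[C@H](c2ccc(OC)cc2)[C@H]1[C@H]1C(=O)c2ccc(OC)cc2O[C@H]1c1ccc(OC)cc1 | intermediate
12 | meso-(2S,3R,2''R,3''S)-7,7''-dimethoxy-2,2''-bis(4-methoxyphenyl)-3,3''-bichroman-4,4''-dione (both rings 2,3-trans) | O=C1c2ccc(OC)cc2O[C@H](c2ccc(OC)cc2)[C@H]1[C@@H]1C(=O)c2ccc(OC)cc2O[C@H]1c1ccc(OC)cc1 | intermediate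
13 | meso-(2S,3R,2''R,3''S)-7,7''-dihydroxy-2,2''-bis(4-hydroxyphenyl)-3,3''-bichroman-4,4''-dione | O=C1c2ccc(O)cc2O[C@H](c2ccc(O)cc2)[C@H]1[C@@H]1C(=O)c2ccc(O)cc2O[C@H]1c1ccc(O)cc1 | target

**Step count.** Total: 7 steps (steps 1 and 2 run in parallel). Longest linear sequence: 6 steps (step 1 or step 2, then steps 3 to 7).

**Steps most likely to fail**

Risk 1, step 3 (key step). The cycloaddition of the hindered 1,4-diaryl diene may be slower than thermal oligomerisation of 3, geometric isomerisation of 6, or a hetero-Diels–Alder pathway in which the enone of 6 acts as the four-atom partner. The fallback sets out from 3 and returns at 7. Diene 3 is heated with maleic anhydride (PhMe, reflux), the most dependable dienophile for 1,4-diarylbutadienes, to give the all-cis endo anhydride F1, in which the cis aryl relation is again set by the suprafacial addition. MeOH with catalytic H2SO4 at reflux should convert it into the all-cis dimethyl ester F2, and NaOMe in MeOH should equilibrate this to the trans-diester F3. MeNHOMe·HCl with i-PrMgCl (THF, −20 °C) should give the trans bis(N-methoxy-N-methylamide) F4. Twofold addition of 2-fluoro-4-methoxyphenylmagnesium bromide F5 (from commercial 4-bromo-3-fluoroanisole, Mg, LiCl, THF, 0 °C) should then deliver 7.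

Risk 2, step 6. Retro-aldol fragmentation or dehydration of the β-hydroxy ketone may outrun aryl ether formation, methoxide may attack the fluoroarene, or the unlike C2/C2'' relation may be eroded by reversible ring opening to a chalcone while C3'' equilibrates. The fallback sets out from 9 and returns at 12. The formates are removed under near-neutral conditions (KHCO3, MeOH, 0 °C) and diol 10 is isolated and silylated (TMSCl, imidazole, CH2Cl2) to the bis(trimethylsilyl) ether F6. Catalytic CsF in DMF should then trigger desilylative nucleophilic aromatic substitution, in which free alkoxide is present only transiently and the displaced fluoride carries the chain, to give 11. A separate, monitored epimerisation with catalytic DBU in CH2Cl2 at rt should convert 11 into 12.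

Risk 3, step 5. Hydride rather than carbon migration in the Criegee adduct would give carboxylic acids, and enolisation of the α-aryl aldehyde would scramble C2/C2''. The fallback sets out from 8 and re-enters at 10 (generated in the flask under the step 6 conditions), then 12. Aldehyde-selective methylation with MeTi(OiPr)3 (THF, −40 → 0 °C) should give the bis(secondary alcohol) F7 as a mixture of carbinol epimers. Dess–Martin periodinane should oxidise it to the bis(methyl ketone) F8. Baeyer–Villiger oxidation with mCPBA/NaHCO3 should then give the diacetate F9, since a secondary benzylic carbon migrates reliably in preference to methyl and with retention. F9 is methanolysed under the step 6 conditions exactly as 9.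

Further compounds
F1 | step 3 | all-cis-3,6-bis(4-methoxyphenyl)cyclohex-4-ene-1,2-dicarboxylic anhydride (meso endo adduct) | C1=C[C@H](c2ccc(OC)cc2)[C@@H]2C(=O)OC(=O)[C@@H]2[C@@H]1c1ccc(OC)cc1
F2 | step 3 | dimethyl all-cis-3,6-bis(4-methoxyphenyl)cyclohex-4-ene-1,2-dicarboxylate (meso) | C1=C[C@H](c2ccc(OC)cc2)[C@H](C(=O)OC)[C@H](C(=O)OC)[C@@H]1c1ccc(OC)cc1
F3 | step 3 | rac-dimethyl cis-3,6-bis(4-methoxyphenyl)cyclohex-4-ene-trans-1,2-dicarboxylate | C1=C[C@H](c2ccc(OC)cc2)[C@H](C(=O)OC)[C@@H](C(=O)OC)[C@@H]1c1ccc(OC)cc1
F4 | step 3 | rac-cis-3,6-bis(4-methoxyphenyl)cyclohex-4-ene-trans-1,2-bis(N-methoxy-N-methylcarboxamide) | C1=C[C@H](c2ccc(OC)cc2)[C@H](C(=O)N(C)OC)[C@@H](C(=O)N(C)OC)[C@@H]1c1ccc(OC)cc1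
F5 | step 3 | 2-fluoro-4-methoxyphenylmagnesium bromide | COc1ccc([Mg]Br)c(F)c1
F6 | step 6 | rac-1,4-bis(2-fluoro-4-methoxyphenyl)-2,3-bis[(4-methoxyphenyl)(trimethylsilyloxy)methyl]butane-1,4-dione (bis(trimethylsilyl) ether of 10) | C[Si](C)(C)O[C@H](c1ccc(OC)cc1)[C@H](C(=O)c1ccc(OC)cc1F)[C@@H](C(=O)c1ccc(OC)cc1F)[C@@H](O[Si](C)(C)C)c1ccc(OC)cc1
F7 | step 5 | 4,5-bis(2-fluoro-4-methoxybenzoyl)-3,6-bis(4-methoxyphenyl)octane-2,7-diol (carbinol epimers; C3–C6 as in 8) | CC(O)[C@H](c1ccc(OC)cc1)[C@H](C(=O)c1ccc(OC)cc1F)[C@@H](C(=O)c1ccc(OC)cc1F)[C@@H](C(C)O)c1ccc(OC)cc1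
F8 | step 5 | rac-4,5-bis(2-fluoro-4-methoxybenzoyl)-3,6-bis(4-methoxyphenyl)octane-2,7-dione | CC(=O)[C@H](c1ccc(OC)cc1)[C@H](C(=O)c1ccc(OC)cc1F)[C@@H](C(=O)c1ccc(OC)cc1F)[C@@H](C(C)=O)c1ccc(OC)cc1
F9 | step 5 | rac-2,3-bis(2-fluoro-4-methoxybenzoyl)-1,4-bis(4-methoxyphenyl)butane-1,4-diyl diacetate | CC(=O)O[C@H](c1ccc(OC)cc1)[C@H](C(=O)c1ccc(OC)cc1F)[C@@H](C(=O)c1ccc(OC)cc1F)[C@@H](OC(C)=O)c1ccc(OC)cc1
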